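**Retrosynthetic overview**

1. Arteminorin C is a C3–C3' linked bicoumarin: unit A is the 7-hydroxy-6,8-dimethoxycoumarin (unprimed locants), unit B the 6,7-dihydroxycoumarin (primed locants). The strategy rests on the benzene ring of unit A: O1, the C8 methoxy, O7 and the C6 methoxy sit on four adjacent carbons, so C4a is the only unsubstituted carbon ortho to O1 and lies para to O7. An electrophilic C4 can therefore close a lactone only there.
2. Last disconnection: the C7 methyl ether and the 6',7'-methylenedioxy acetal are both removed with BCl3.
3. Key disconnection: C4–C4a and O1–C2 of unit A, by Pechmann-type condensation of 2,3,4-trimethoxyphenol with the dimethylaminomethylene derivative of the unit B coumarin-3-acetate.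
4. Ring order: the pyranone ring of unit B is made first (Perkin-type condensation of 6-formylsesamol with succinic anhydride), the pyranone ring of unit A second (key step).
5. Starting materials: 2,3,4-trimethoxybenzaldehyde, sesamol, succinic anhydride.

Key step: step 5

Remark: the enamine partner is carried as its methyl ester, so that the methanol released by DMF dimethyl acetal cannot scramble the ester; the alkoxy group is lost in the ring closure.

**Route**

Step 1
Reactants: 1 2,3,4-trimethoxybenzaldehyde
Product: 3 2,3,4-trimethoxyphenol, via 2,3,4-trimethoxyphenyl formate 2 (not isolated)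
Conditions: 30% aq. H2O2, H2SO4 (cat.), MeOH, rt
Reagents that add atoms: hydrogen peroxide, OO
Why: Acid-catalysed Dakin (Baeyer-Villiger-type) oxidation, in which the hydroperoxide adduct of the aldehyde rearranges with migration of the electron-rich aryl group (ortho and para methoxy) to formate 2, which methanol cleaves in the same pot to phenol 3.

Step 2
Reactants: 4 sesamol (1,3-benzodioxol-5-ol)
Product: 6 6-hydroxy-1,3-benzodioxole-5-carbaldehyde (6-formylsesamol), via 6-(hydroxymethyl)sesamol 5 (not isolated)
Conditions: MgCl2, Et3N, (CH2O)n, MeCN, reflux; then aq. HCl
Reagents that add atoms: formaldehyde (as paraformaldehyde), C=O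
Why: Magnesium-mediated ortho-formylation of a phenol, in which the magnesium phenoxide delivers formaldehyde to the less hindered ortho carbon C6 (para to a ring oxygen) to give 5 and a second formaldehyde accepts hydride (Oppenauer-type) to leave the salicylaldehyde.

Step 3
Reactants: 6 6-hydroxy-1,3-benzodioxole-5-carbaldehyde; 7 succinic anhydride
Product: 8 2-(6-oxo-6H-[1,3]dioxolo[4,5-g]chromen-7-yl)acetic acid
Conditions: NaO2CCH2CH2CO2Na (anhydrous), neat, 180 °C; then aq. HCl
Reagents that add atoms: none
Why: Perkin-type condensation of a salicylaldehyde with succinic anhydride, in which the anhydride enolate adds to the aldehyde, the phenol oxygen lactonises on the nearer carbonyl and dehydration gives the coumarin (pyranone ring of unit B), leaving the second carboxyl as the C3' acetic acid side chain.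

Step 4
Reactants: 8 2-(6-oxo-6H-[1,3]dioxolo[4,5-g]chromen-7-yl)acetic acid
Product: 10 methyl (E)-3-(dimethylamino)-2-(6-oxo-6H-[1,3]dioxolo[4,5-g]chromen-7-yl)acrylate, via methyl ester 9 (not isolated)
Conditions: Me2NCH(OMe)2 (excess), DMF, 60 °C then 110 °C
Reagents that add atoms: N,N-dimethylformamide dimethyl acetal, COC(OC)N(C)C
Why: The formamide acetal first O-methylates the carboxylic acid (standard esterification with DMF acetals) and on heating condenses with the CH2 group activated by the ester and the coumarin-3-yl ring (aminomethylenation of an arylacetate), the push-pull alkene forming as the E isomer with NMe2 trans to the ester.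

Step 5
Reactants: 3 2,3,4-trimethoxyphenol; 10 methyl (E)-3-(dimethylamino)-2-(6-oxo-6H-[1,3]dioxolo[4,5-g]chromen-7-yl)acrylate
Product: 12 7-O-methyl-6',7'-O-methylene arteminorin C [7-(6,7,8-trimethoxy-2-oxo-2H-chromen-3-yl)-6H-[1,3]dioxolo[4,5-g]chromen-6-one], via Mannich adduct 11 (not isolated)
Conditions: CH3SO3H (neat), rt → 60 °C; then ice water
Reagents that add atoms: none
Why: This is a Pechmann-type condensation of a phenol with a 2-substituted 3-(dimethylamino)acrylate (a masked alpha-formyl ester), the known acid-mediated route to 3-substituted coumarins. CH3SO3H protonates 10 at the alpha carbon to an iminium ion, which C6 of phenol 3 (the future C4a) attacks in a Friedel-Crafts/Mannich step to give 11 and the C4–C4a bond. The phenol oxygen then acylates on the methyl ester by addition-elimination (6-exo-trig lactonisation, forming O1–C2 and closing the pyranone ring of unit A), and loss of dimethylammonium across C3–C4 gives the aromatic pyranone of 12. No stereocentre remains, since the two formed unselectively in 11 are destroyed by the elimination. The step needs carbon attack ortho to the phenol oxygen and not at C5 of 3: C6 is activated by the ortho hydroxyl and the para methoxy, the other ortho carbon carries a methoxy group, and only the C6 adduct can lactonise, whereas adducts elsewhere remain benzylic ammonium ions that can revert in the strong acid. The methylenedioxy acetal, the existing lactone and the aryl methyl ethers should tolerate CH3SO3H at this temperature.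

Step 6
Reactants: 12 7-O-methyl-6',7'-O-methylene arteminorin C
Product: 13 arteminorin C
Conditions: BCl3 (1 M in CH2Cl2, ca. 6 equiv), CH2Cl2, −20 °C → rt; then H2O, 1 M HCl
Reagents that add atoms: none
Why: Lewis-acid ether cleavage with BCl3, which is known to open aryl methylenedioxy acetals in the presence of ordinary aryl methyl ethers and to cleave hindered methyl ethers flanked by two ortho oxygens; the C7 methoxy is twisted out of plane between its neighbours and its phenoxide is vinylogous to the C2 carbonyl, whereas the planar C6 methoxy and the less basic C8 methoxy next to the lactone oxygen should persist at or below room temperature, and aqueous work-up frees the three phenols.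

**Compound list**

1 | 2,3,4-trimethoxybenzaldehyde | COc1ccc(C=O)c(OC)c1OC | starting material
2 | 2,3,4-trimethoxyphenyl formate | COc1ccc(OC=O)c(OC)c1OC | intermediate
3 | 2,3,4-trimethoxyphenol | COc1ccc(O)c(OC)c1OC | intermediate
4 | sesamol (1,3-benzodioxol-5-ol) | Oc1ccc2OCOc2c1 | starting material
5 | 6-(hydroxymethyl)-1,3-benzodioxol-5-ol (6-(hydroxymethyl)sesamol) | OCc1cc2OCOc2cc1O | intermediate
6 | 6-hydroxy-1,3-benzodioxole-5-carbaldehyde | O=Cc1cc2OCOc2cc1O | intermediate
7 | succinic anhydride | O=C1CCC(=O)O1 | starting material
8 | 2-(6-oxo-6H-[1,3]dioxolo[4,5-g]chromen-7-yl)acetic acid | OC(=O)Cc1cc2cc3OCOc3cc2oc1=O | intermediate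
9 | methyl 2-(6-oxo-6H-[1,3]dioxolo[4,5-g]chromen-7-yl)acetate | COC(=O)Cc1cc2cc3OCOc3cc2oc1=O | intermediate
10 | methyl (E)-3-(dimethylamino)-2-(6-oxo-6H-[1,3]dioxolo[4,5-g]chromen-7-yl)acrylate | COC(=O)/C(=C/N(C)C)c1cc2cc3OCOc3cc2oc1=O | intermediate
11 | methyl 3-(dimethylamino)-3-(2-hydroxy-3,4,5-trimethoxyphenyl)-2-(6-oxo-6H-[1,3]dioxolo[4,5-g]chromen-7-yl)propanoate (Mannich adduct, mixture of diastereomers) | COC(=O)C(c1cc2cc3OCOc3cc2oc1=O)C(N(C)C)c1cc(OC)c(OC)c(OC)c1O | intermediate
12 | 7-O-methyl-6',7'-O-methylene arteminorin C, 7-(6,7,8-trimethoxy-2-oxo-2H-chromen-3-yl)-6H-[1,3]dioxolo[4,5-g]chromen-6-one | COc1cc2cc(-c3cc4cc5OCOc5cc4oc3=O)c(=O)oc2c(OC)c1OC | intermediate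
13 | arteminorin C, 3-(6,7-dihydroxy-2-oxo-2H-chromen-3-yl)-7-hydroxy-6,8-dimethoxy-2H-chromen-2-one | COc1cc2cc(-c3cc4cc(O)c(O)cc4oc3=O)c(=O)oc2c(OC)c1O | target

**Step count**

Total steps: 6. Longest linear sequence: 5 steps (sesamol 4 to 13 through steps 2, 3, 4, 5 and 6).

**Steps most likely to fail**

1. Step 5 (key step). Carbon-carbon bond formation at the only moderately activated C6 of phenol 3 may be slow, so that the protonated enamino ester hydrolyses or oligomerises first. Competing attack at C5 of 3 (ortho to the C4 methoxy) would drain material into open-chain acrylates that cannot lactonise. The fallback sets out from phenol 3 and acid 8 and comes back at 12. Phenol 3 would be ortho-formylated with MgCl2, Et3N and paraformaldehyde in MeCN (the conditions of step 2), passing through 6-(hydroxymethyl)-2,3,4-trimethoxyphenol F1 to 2-hydroxy-3,4,5-trimethoxybenzaldehyde F2. The magnesium phenoxide can deliver the formyl group only to the single free ortho carbon, so the arene carbon-carbon bond is made without a regiochemical question. F2 and acid 8 would then be condensed under Perkin-Oglialoro conditions (Ac2O, Et3N, 120 °C), the standard route from salicylaldehydes and arylacetic acids to 3-arylcoumarins, to give 12, which re-enters at step 6.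

2. Step 6. The C8 methoxy is also flanked by two oxygens and may be lost together with, or instead of, the C7 methoxy. Opening of the acetal on the electron-poor coumarin may also lag, so that forcing it erodes the methyl ethers. The fallback sets out from 12 and comes back at 13. The two cleavages are separated and the methyl ether is removed by a nucleophilic instead of a Lewis-acid mechanism. Heating 12 with LiCl in DMF (about 150 °C) should demethylate by SN2 attack of chloride only at the ether whose phenoxide is stabilised, the C7 ether vinylogous to the C2 carbonyl, giving 6',7'-O-methylene arteminorin C F3. The acetal should survive, because chloride opening of the OCH2O bridge gives a chloromethyl ether that recloses. F3 would then be treated with a limited amount of BCl3 in CH2Cl2 at 0 °C, which now has only the acetal to open, and aqueous work-up gives 13.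

3. Step 3. The aldehyde of 6 is deactivated by the ortho hydroxyl and the para ring oxygen, so the melt condensation at 180 °C may be slow and accompanied by decarboxylation and tar formation. The fallback sets out from sesamol 4 and comes back at methyl ester 9, building the unit B pyranone by a Pechmann closure instead. Dimethyl succinate would be formylated with methyl formate and NaOMe (crossed Claisen condensation) to dimethyl 2-formylsuccinate F4. Condensation of 4 with F4 in CH3SO3H should close the ring at the free carbon ortho to the hydroxyl and para to a ring oxygen, giving 9 directly. Compound 9 is then heated with DMF dimethyl acetal as in the second stage of step 4 to give 10.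

**Further compounds**

F1 | step 5 | 6-(hydroxymethyl)-2,3,4-trimethoxyphenol | COc1cc(CO)c(O)c(OC)c1OC
F2 | step 5 | 2-hydroxy-3,4,5-trimethoxybenzaldehyde | COc1cc(C=O)c(O)c(OC)c1OC
F3 | step 6 | 6',7'-O-methylene arteminorin C, 7-(7-hydroxy-6,8-dimethoxy-2-oxo-2H-chromen-3-yl)-6H-[1,3]dioxolo[4,5-g]chromen-6-one | COc1cc2cc(-c3cc4cc5OCOc5cc4oc3=O)c(=O)oc2c(OC)c1O
F4 | step 3 | dimethyl 2-formylsuccinate | COC(=O)CC(C=O)C(=O)OC
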